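## Structural features

The target is a 3,3a-dihydro-1-benzofuran-6(2H)-one. An oxolane (ring B: O1, C2, C3, C3a, C7a) is fused through the C3a–C7a bond to a cross-conjugated cyclohexa-2,5-dienone (ring C: C3a, C4, C5, C6, C7, C7a), and a 3,4,5-trimethoxyphenyl group (ring A) sits on C2. Ring C is unsymmetrical: the C4=C5 arm is an α-methoxy enone, while the C7=C7a arm is a vinylogous ester whose oxygen is O1. Three contiguous stereocentres run C2 (R), C3 (S), C3a (S); aryl and methyl are cis on ring B, and the allyl group on quaternary C3a is trans to the methyl. Several groups are fragile: the 3a-allyl dienone can shift its allyl group to C5 or C7 ([3,3] or acid-induced, with aromatisation as driving force); ionisation of the benzylic C2–O1 bond would epimerise C2; and the terminal alkene forbids hydrogenation and is exposed to electrophilic palladium. The real difficulty is the all-carbon quaternary stereocentre C3a, flanked by the C3 stereocentre and embedded in a non-aromatic, highly oxidised ring. The key step exploits that C3a lies para to the C6 carbonyl and is bonded to C4, the β-carbon of the C4=C5–C6 enone whose α-carbon C5 is methoxylated. This is the retron of a Michael–aldol (Robinson) annulation in which C3a and C4 come from an α-branched aldehyde and C5, C6, C7 and C7a from methoxymethyl vinyl ketone.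

## Logic of the disconnections

24 to 22. No skeletal bond is cut; the C7=C7a double bond is taken back to C7H2–C7aH. The vinylogous ester, together with the 3a-allyl dienone, is the most sensitive array of the molecule and is therefore created last. The gain is a plain β-alkoxy ketone. The forward step must dehydrogenate at or below room temperature, without acid and without palladium; its regiochemistry is fixed because only C7 carries α-hydrogens.

22 to 20. The O1–C7a bond is cut (retro-oxa-Michael), which removes ring B and the temporary C7a stereocentre. This exposes a cross-conjugated dienone whose C2 oxygen is silylated. The forward step needs the liberated alkoxide to choose C7a over C4; the C5 methoxy group is relied on for that, and cis ring fusion is the only possible outcome.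

20 to 17. The C7=C7a double bond is removed again, leading to the 4,4-disubstituted 2-methoxycyclohexenone that a Robinson annulation delivers directly. The forward dehydrogenation can start only at C7. It must not use a divalent palladium enolate, because such a species at C7 stands 1,3 to the allyl group and could insert the alkene.

17 to 11 and 14. C3a–C7a and C4=C5 are cut. This removes ring C and the quaternary stereocentre in one operation and leaves an α-branched aldehyde and a four-carbon enone. The forward step must form C3a–C7a on one face of a planar enamine carbon. The α-configuration of 11 is irrelevant, so 11 is used as both C2 epimers.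

11 to 9 and 10. The C3a–CH2 (allyl) bond is cut. The gain is an α-unbranched aldehyde. The forward α-allylation has no stereochemical task but must stop after one allyl group.

9 to 8 to 6 to 5. These are functional-group changes only: the aldehyde carbon is the terminal carbon of a vinyl group, and the benzylic oxygen is silylated. The forward sequence needs anti-Markovnikov hydration of the alkene and an oxidation that stops at the aldehyde. The silyl ether is chosen so that its later removal by fluoride triggers the ring B closure.

5 to 1 and 2. The C2–C3 bond is cut. Both stereocentres of the side chain are set in one crotyl transfer to an aromatic aldehyde. The forward step must preserve the Z geometry of the crotyl unit (syn relationship) and control the aldehyde face by the reagent.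

14 to 13 to 12. The acyl–vinyl bond is cut. Direct addition of a vinyl Grignard reagent to an acid chloride would over-add, so the forward route passes through the N-methoxy-N-methylamide. The released amine must be kept from adding to the enone.

## Other disconnections considered

Alternative 1: The cut is the C2–C3 bond of ring B, made while ring C is still a benzene ring carrying the C5 methoxy group and a silylated C6 phenol. In the forward direction the aryldiazoacetate A2 would be decomposed by Rh2(S-PTTL)4, and the donor/acceptor carbene would insert into the benzylic ether C–H bond, closing ring B to the cis ester A1.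
- In its favour: C2 and C3 are made together in one catalytic, reagent-controlled step of a well-tried reaction type. All compounds up to A1 are robust arenes. The ring C oxygens come with the starting phenol, so no dehydrogenation is needed. On these three points it is the equal or the better of the chosen plan, which spends a stoichiometric chiral borane and two late oxidations.
- Against it here: A1 has an ester where the target has a methyl group, so about three reduction/deoxygenation steps follow. During these, C3 (benzylic and α to the ester) can epimerise to the trans series.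
- The larger problem is C3a, which is left to the end. It would be made by dearomatising C-allylation of the freed phenol para to the C6 oxygen. This must beat O-allylation and attack at the unsubstituted C7, and nothing in the substrate secures that. Its facial course should be correct (anti to the C3 methyl), which is equal to the chosen plan in outcome.
- Comparison: the chosen plan makes the quaternary centre by C–C bond formation at an enamine carbon under catalyst control, before any sensitive dienone exists. Alternative 1 makes it by breaking aromaticity in the last step. The step counts are about equal (roughly five steps to A2, the insertion, then about five more), but alternative 1 carries its largest risk at the end.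

Alternative 2: The cut is O1–C7a in a compound without the C5 methoxy group, the prochiral dienone acetate A4. In the forward direction K2CO3 in methanol would cleave the acetate, and the alkoxide would add to one of the two enone β-carbons to give the cis-fused ketone A3.
- In its favour: the quaternary carbon of A4 is not a stereocentre, so no asymmetric C–C bond formation at a congested carbon is required. On this point it is better than the chosen plan. The ring closure is the same 5-exo-trig oxa-Michael addition as step 10 of the chosen plan, so the two are equal there. The reagents are trivial.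
- Against it here: the two enone arms are diastereotopic. They differ only in whether the C3 methyl ends up cis to the allyl CH2 or to the ring carbon C4. This is a small difference, and because the addition is reversible the outcome would rest on a small energy gap. In the chosen plan the same closure has to distinguish two constitutionally different arms, which the C5 methoxy group differentiates electronically.
- A3 also lacks the C5 methoxy group and the C7=C7a bond. Oxygenation and methylation at C5 (about three steps) and a dehydrogenation would follow. A4 itself still needs its quaternary carbon built with the side-chain stereodiad attached.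
- Comparison: the mechanism of the key step is simpler, but the stereochemical decision is less secure and the sequence after the key step is longer (about four or five steps against three).

Alternative 3: The cuts are C2–C3 and the acyl O1–C7a bond, leading to the lactone A5 from crotonaldehyde A6 and 1. In the forward direction a chiral triazolium-derived carbene would convert A6 into a homoenolate equivalent that adds to 1, and the resulting alkoxide would be acylated by the acyl azolium, closing ring B as the cis lactone A5.
- In its favour: one catalytic step from two bulk aldehydes gives ring B with C2 and C3 set and C7a already at the carboxyl level. This is the shortest entry to the C2/C3 pair of all the plans. It equals the chosen plan in step count for these two centres and is better in reagent economy.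
- Against it here: homoenolate annulations are best established for β-aryl enals. For a β-methyl enal and a simple aryl aldehyde, the cis/trans preference and the enantiocontrol are less assured than in a crotylboration, and benzoin-type pathways compete.
- A5 contains neither C4–C7 nor the allyl group. C3a must be alkylated twice, four carbons of ring C attached, and the lactone carbonyl turned into the enol ether carbon C7a. This is about eight further steps through β-dicarbonyl intermediates in which the lactone can open. Control of the second alkylation by the C3 methyl is plausible and is a fair point for this plan.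
- Comparison: it is better in its first step and simpler in how the quaternary centre would be controlled (substrate control in a lactone enolate alkylation), but clearly longer overall than the chosen plan.

Key step: step 8

Assumption: one antipode of the amine–thiourea favours delivery to the Si face of C3a; which antipode does this for so bulky an α-substituent is settled in the first run, and the route is written for it.

Remark: the descriptors of 11, 17 and 24 were cross-checked atom by atom (C3 and C4 of 11 are C3 and C2 of 24; C4 of 17 is C3a of 24). 11 carries no descriptor at C2 because the enamine of step 8 removes that centre.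

## Route

Step 1
Reactants: 1 3,4,5-trimethoxybenzaldehyde; 2 cis-but-2-ene
Product: 5 (1R,2S)-2-methyl-1-(3,4,5-trimethoxyphenyl)but-3-en-1-ol, via (Z)-crotylpotassium 3 (not isolated), via (Z)-crotylbis(isopinocampheyl)borane 4 (not isolated)
Conditions: 2, KOtBu, n-BuLi, THF, −78 → −45 °C; (+)-B-methoxydiisopinocampheylborane [from (−)-α-pinene], −78 °C; BF3·OEt2; 1, −78 °C; then NaOH, H2O2, 0 °C → rt
Reagents that add atoms: none
Why: Asymmetric (Z)-crotylboration: metalation of 2 gives the configurationally stable (Z)-crotylpotassium, which is transferred to boron; the chair Zimmerman–Traxler transition state turns the Z geometry into the syn C2/C3 relationship, and the isopinocampheyl groups from (−)-α-pinene direct the crotyl group to the Re face of the aryl aldehyde, so that C2 (R) and C3 (S) of the target are set here.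

Step 2
Reactants: 5 (1R,2S)-2-methyl-1-(3,4,5-trimethoxyphenyl)but-3-en-1-ol
Product: 6 tert-butyldimethyl{[(1R,2S)-2-methyl-1-(3,4,5-trimethoxyphenyl)but-3-en-1-yl]oxy}silane
Conditions: TBSOTf, 2,6-lutidine, CH2Cl2, −78 → 0 °C
Reagents that add atoms: tert-butyldimethylsilyl trifluoromethanesulfonate, CC(C)(C)[Si](C)(C)OS(=O)(=O)C(F)(F)F
Why: Silylation of a hindered secondary benzylic alcohol with a silyl triflate and a hindered base; the basic medium prevents ionisation at the electron-rich benzylic carbon, and the silyl ether is stable to every step up to the fluoride of step 10.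

Step 3
Reactants: 6 tert-butyldimethyl{[(1R,2S)-2-methyl-1-(3,4,5-trimethoxyphenyl)but-3-en-1-yl]oxy}silane
Product: 8 (3S,4R)-4-(tert-butyldimethylsilyloxy)-3-methyl-4-(3,4,5-trimethoxyphenyl)butan-1-ol, via B-alkyl-9-borabicyclononane 7 (not isolated)
Conditions: 9-BBN, THF, 0 °C → rt; then NaOH, H2O2, 0 °C → rt
Reagents that add atoms: hydrogen peroxide, OO
Why: Hydroboration–oxidation: the bulky borane places boron on the terminal carbon of the monosubstituted alkene, and alkaline peroxide replaces boron by hydroxyl; the silyl ether and both stereocentres are untouched.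

Step 4
Reactants: 8 (3S,4R)-4-(tert-butyldimethylsilyloxy)-3-methyl-4-(3,4,5-trimethoxyphenyl)butan-1-ol
Product: 9 (3S,4R)-4-(tert-butyldimethylsilyloxy)-3-methyl-4-(3,4,5-trimethoxyphenyl)butanal
Conditions: Dess–Martin periodinane, NaHCO3, CH2Cl2, 0 °C → rt
Reagents that add atoms: none
Why: Buffered Dess–Martin oxidation stops at the aldehyde; the nearest stereocentre is β to the new carbonyl and cannot epimerise.

Step 5
Reactants: 9 (3S,4R)-4-(tert-butyldimethylsilyloxy)-3-methyl-4-(3,4,5-trimethoxyphenyl)butanal; 10 allyl acetate
Product: 11 (3S,4R)-2-allyl-4-(tert-butyldimethylsilyloxy)-3-methyl-4-(3,4,5-trimethoxyphenyl)butanal (both C2 epimers)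
Conditions: Pd(PPh3)4 (5 mol %), pyrrolidine (30 mol %), DMSO, rt
Reagents that add atoms: none
Why: Tsuji–Trost α-allylation of an aldehyde by combined enamine and zerovalent palladium catalysis: the pyrrolidine enamine of 9 attacks the π-allylpalladium complex formed from 10; the α-branched product forms a pyrrolidine enamine only slowly, which limits a second allylation, and the new centre needs no control because step 8 planarises it.

Step 6
Reactants: 12 methoxyacetyl chloride
Product: 13 N,2-dimethoxy-N-methylacetamide
Conditions: MeNHOMe·HCl, pyridine, CH2Cl2, 0 °C → rt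
Reagents that add atoms: N,O-dimethylhydroxylamine hydrochloride, CNOC.Cl
Why: Acylation of the hydroxylamine by the acid chloride gives the N-methoxy-N-methylamide, the acyl donor that allows a single addition of a Grignard reagent.

Step 7
Reactants: 13 N,2-dimethoxy-N-methylacetamide
Product: 14 1-methoxybut-3-en-2-one
Conditions: CH2=CHMgBr, THF, −78 → 0 °C; inverse quench into cold aqueous HCl
Reagents that add atoms: vinylmagnesium bromide, C=C[Mg]Br
Why: Weinreb ketone synthesis: the chelated tetrahedral adduct survives until work-up, so no second addition occurs; the cold acidic inverse quench protonates the released amine before it can add to the enone, which is used promptly and kept cold.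

Step 8
Reactants: 11 (3S,4R)-2-allyl-4-(tert-butyldimethylsilyloxy)-3-methyl-4-(3,4,5-trimethoxyphenyl)butanal (both C2 epimers); 14 1-methoxybut-3-en-2-one
Product: 17 (4R)-4-allyl-4-[(1R,2S)-1-(tert-butyldimethylsilyloxy)-1-(3,4,5-trimethoxyphenyl)propan-2-yl]-2-methoxycyclohex-2-en-1-one, via keto aldehyde 15 (not isolated), via aldol adduct 16 (not isolated)
Conditions: 1-(trans-2-aminocyclohexyl)-3-[3,5-bis(trifluoromethyl)phenyl]thiourea (20 mol %, the antipode that gives (4R)-17), PhCO2H (20 mol %), 14 (2 equiv), toluene (1 M), rt; then pyrrolidine, AcOH (30 mol % each), 40 °C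
Reagents that add atoms: none
Why: The primary amine of the catalyst condenses with 11 to a secondary enamine, which erases C2 of 11 and places the bulky C3 branch anti to nitrogen, while the thiourea hydrogen-bonds the carbonyl of 14 and delivers its β-carbon to the enamine carbon, forming C3a–C7a (Michael addition); hydrolysis releases 15. The closest known reaction type is the primary-amine-catalysed asymmetric Robinson annulation of α-branched aldehydes with vinyl ketones to 4,4-disubstituted cyclohexenones; the α-substituent here is larger than usual, hence the high concentration and the acid co-catalyst. Ring C then closes by an amine-mediated 6-(enolendo)-exo-trig aldol addition of C5 to the aldehyde carbon C4 to give 16, and E1cB loss of water gives the C4=C5 enol ether of 17. The only new stereocentre that survives is C3a: it is set in the Michael step, which has to take place on the Si face of the enamine carbon (priorities C4 > C3 > allyl CH2), and this is the task of the catalyst antipode, with the C3 stereocentre as a second, weaker influence. Regioselectivity of the ring closure is secured by the substrate, since enolisation toward C7 could close only a four-membered ring and α-oxygenated ketones react preferentially at the oxygenated carbon. Because 11 is a single enantiomer at C3 and C4, attack on the wrong face gives a diastereomer of 17 that can be removed by chromatography, so the step needs diastereoselectivity and not enantioselectivity. Neither C3 nor the benzylic carbon is acidic, and the silyl ether tolerates the buffered amine medium.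

Step 9
Reactants: 17 (4R)-4-allyl-4-[(1R,2S)-1-(tert-butyldimethylsilyloxy)-1-(3,4,5-trimethoxyphenyl)propan-2-yl]-2-methoxycyclohex-2-en-1-one
Product: 20 (4S)-4-allyl-4-[(1R,2S)-1-(tert-butyldimethylsilyloxy)-1-(3,4,5-trimethoxyphenyl)propan-2-yl]-2-methoxycyclohexa-2,5-dien-1-one, via lithium dienolate 18 (not isolated), via C6 sulfilimine 19 (not isolated)
Conditions: LiN(iPr)2, THF, −78 °C; then PhS(Cl)=NtBu, −78 °C; NaHCO3 (aq)
Reagents that add atoms: none
Why: Mukaiyama dehydrogenation: deprotonation is possible only at C7 (C5 has no hydrogen, C3a is quaternary), the enolate attacks sulfur of N-tert-butylbenzenesulfinimidoyl chloride, and the sulfilimine loses a C7a hydrogen by syn-elimination at −78 °C. The method is palladium-free, so the allyl group 1,3 to C7 cannot be drawn into a cycloalkenylation, and the low temperature avoids a [3,3] shift of the allyl group in the dienone.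

Step 10
Reactants: 20 (4S)-4-allyl-4-[(1R,2S)-1-(tert-butyldimethylsilyloxy)-1-(3,4,5-trimethoxyphenyl)propan-2-yl]-2-methoxycyclohexa-2,5-dien-1-one
Product: 22 (2R,3S,3aS,7aR)-3a-allyl-5-methoxy-3-methyl-2-(3,4,5-trimethoxyphenyl)-3,3a,7,7a-tetrahydro-1-benzofuran-6(2H)-one, via hydroxy dienone 21 (not isolated)
Conditions: Bu4NF, THF, 0 °C → rt; NH4Cl (aq)
Reagents that add atoms: none
Why: Fluoride cleaves the Si–O bond and the resulting alkoxide closes ring B by 5-exo-trig oxa-Michael addition to C7a. C7a is preferred over C4 because C4 is the β-carbon of the C5 enol ether and is deactivated, and because the product keeps the donor-stabilised methoxy enone; only the cis ring fusion is geometrically possible, and the temporary C7a centre is removed in step 11.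

Step 11
Reactants: 22 (2R,3S,3aS,7aR)-3a-allyl-5-methoxy-3-methyl-2-(3,4,5-trimethoxyphenyl)-3,3a,7,7a-tetrahydro-1-benzofuran-6(2H)-one
Product: 24 (2R,3S,3aS)-3a-allyl-5-methoxy-3-methyl-2-(3,4,5-trimethoxyphenyl)-3,3a-dihydro-1-benzofuran-6(2H)-one, via trimethylsilyl enol ether 23 (not isolated)
Conditions: TMSOTf, Et3N, CH2Cl2, −20 → 0 °C; solvent exchange; 2-iodoxybenzoic acid (IBX), 4-methoxypyridine N-oxide, DMSO, rt; NaHCO3 (aq)
Reagents that add atoms: none
Why: Soft enolisation can go only toward C7 and avoids a free enolate that could expel O1; oxidation of silyl enol ethers to enones by the IBX–N-oxide complex at room temperature is a known dehydrogenation, and here only C7a offers a β-hydrogen, so the C7=C7a vinylogous ester results without palladium, heat or acid, and C2, C3 and C3a are not touched.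

## Compound list

1 | 3,4,5-trimethoxybenzaldehyde | O=Cc1cc(OC)c(OC)c(OC)c1 | starting material
2 | cis-but-2-ene | C/C=C\C | starting material
3 | (Z)-crotylpotassium | [K+].C/C=C\[CH2-] | intermediate
4 | (Z)-but-2-en-1-ylbis(isopinocampheyl)borane, isopinocampheyl groups from (−)-α-pinene | C/C=C\CB([C@H]1C[C@H]2C[C@@H]([C@@H]1C)C2(C)C)[C@H]1C[C@H]2C[C@@H]([C@@H]1C)C2(C)C | intermediate
5 | (1R,2S)-2-methyl-1-(3,4,5-trimethoxyphenyl)but-3-en-1-ol | C=C[C@H](C)[C@@H](O)c1cc(OC)c(OC)c(OC)c1 | intermediate
6 | tert-butyldimethyl{[(1R,2S)-2-methyl-1-(3,4,5-trimethoxyphenyl)but-3-en-1-yl]oxy}silane | C=C[C@H](C)[C@@H](O[Si](C)(C)C(C)(C)C)c1cc(OC)c(OC)c(OC)c1 | intermediate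
7 | 9-[(3S,4R)-4-(tert-butyldimethylsilyloxy)-3-methyl-4-(3,4,5-trimethoxyphenyl)butyl]-9-borabicyclo[3.3.1]nonane | C1CCC2CCCC1B2CC[C@H](C)[C@@H](O[Si](C)(C)C(C)(C)C)c1cc(OC)c(OC)c(OC)c1 | intermediate
8 | (3S,4R)-4-(tert-butyldimethylsilyloxy)-3-methyl-4-(3,4,5-trimethoxyphenyl)butan-1-ol | OCC[C@H](C)[C@@H](O[Si](C)(C)C(C)(C)C)c1cc(OC)c(OC)c(OC)c1 | intermediate
9 | (3S,4R)-4-(tert-butyldimethylsilyloxy)-3-methyl-4-(3,4,5-trimethoxyphenyl)butanal | O=CC[C@H](C)[C@@H](O[Si](C)(C)C(C)(C)C)c1cc(OC)c(OC)c(OC)c1 | intermediate
10 | allyl acetate | C=CCOC(C)=O | starting material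
11 | (3S,4R)-2-allyl-4-(tert-butyldimethylsilyloxy)-3-methyl-4-(3,4,5-trimethoxyphenyl)butanal, both C2 epimers | C=CCC(C=O)[C@H](C)[C@@H](O[Si](C)(C)C(C)(C)C)c1cc(OC)c(OC)c(OC)c1 | intermediate
12 | methoxyacetyl chloride | COCC(=O)Cl | starting material
13 | N,2-dimethoxy-N-methylacetamide | COCC(=O)N(C)OC | intermediate
14 | 1-methoxybut-3-en-2-one | COCC(=O)C=C | intermediate
15 | (2R)-2-allyl-2-[(1R,2S)-1-(tert-butyldimethylsilyloxy)-1-(3,4,5-trimethoxyphenyl)propan-2-yl]-6-methoxy-5-oxohexanal | C=CC[C@](C=O)(CCC(=O)COC)[C@H](C)[C@@H](O[Si](C)(C)C(C)(C)C)c1cc(OC)c(OC)c(OC)c1 | intermediate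
16 | (4R)-4-allyl-4-[(1R,2S)-1-(tert-butyldimethylsilyloxy)-1-(3,4,5-trimethoxyphenyl)propan-2-yl]-3-hydroxy-2-methoxycyclohexan-1-one, epimers at C2 and C3 | C=CC[C@@]1(C(O)C(OC)C(=O)CC1)[C@H](C)[C@@H](O[Si](C)(C)C(C)(C)C)c1cc(OC)c(OC)c(OC)c1 | intermediate
17 | (4R)-4-allyl-4-[(1R,2S)-1-(tert-butyldimethylsilyloxy)-1-(3,4,5-trimethoxyphenyl)propan-2-yl]-2-methoxycyclohex-2-en-1-one | C=CC[C@@]1(C=C(OC)C(=O)CC1)[C@H](C)[C@@H](O[Si](C)(C)C(C)(C)C)c1cc(OC)c(OC)c(OC)c1 | intermediate
18 | lithium (4S)-4-allyl-4-[(1R,2S)-1-(tert-butyldimethylsilyloxy)-1-(3,4,5-trimethoxyphenyl)propan-2-yl]-6-methoxycyclohexa-1,5-dien-1-olate | [Li+].C=CC[C@@]1(C=C(OC)C([O-])=CC1)[C@H](C)[C@@H](O[Si](C)(C)C(C)(C)C)c1cc(OC)c(OC)c(OC)c1 | intermediate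
19 | (4S)-4-allyl-6-(N-tert-butyl-S-phenylsulfinimidoyl)-4-[(1R,2S)-1-(tert-butyldimethylsilyloxy)-1-(3,4,5-trimethoxyphenyl)propan-2-yl]-2-methoxycyclohex-2-en-1-one, epimers at C6 and sulfur | C=CC[C@@]1(C=C(OC)C(=O)C(S(=NC(C)(C)C)c2ccccc2)C1)[C@H](C)[C@@H](O[Si](C)(C)C(C)(C)C)c1cc(OC)c(OC)c(OC)c1 | intermediate
20 | (4S)-4-allyl-4-[(1R,2S)-1-(tert-butyldimethylsilyloxy)-1-(3,4,5-trimethoxyphenyl)propan-2-yl]-2-methoxycyclohexa-2,5-dien-1-one | C=CC[C@@]1(C=C(OC)C(=O)C=C1)[C@H](C)[C@@H](O[Si](C)(C)C(C)(C)C)c1cc(OC)c(OC)c(OC)c1 | intermediate
21 | (4S)-4-allyl-4-[(1R,2S)-1-hydroxy-1-(3,4,5-trimethoxyphenyl)propan-2-yl]-2-methoxycyclohexa-2,5-dien-1-one, formed as its tetrabutylammonium alkoxide | C=CC[C@@]1(C=C(OC)C(=O)C=C1)[C@H](C)[C@@H](O)c1cc(OC)c(OC)c(OC)c1 | intermediate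
22 | (2R,3S,3aS,7aR)-3a-allyl-5-methoxy-3-methyl-2-(3,4,5-trimethoxyphenyl)-3,3a,7,7a-tetrahydro-1-benzofuran-6(2H)-one | C=CC[C@]12C=C(OC)C(=O)C[C@H]1O[C@@H](c1cc(OC)c(OC)c(OC)c1)[C@H]2C | intermediate
23 | (2R,3S,3aS,7aR)-3a-allyl-5-methoxy-3-methyl-6-(trimethylsilyloxy)-2-(3,4,5-trimethoxyphenyl)-2,3,3a,7a-tetrahydro-1-benzofuran | C=CC[C@]12C=C(OC)C(O[Si](C)(C)C)=C[C@H]1O[C@@H](c1cc(OC)c(OC)c(OC)c1)[C@H]2C | intermediate
24 | (2R,3S,3aS)-3a-allyl-5-methoxy-3-methyl-2-(3,4,5-trimethoxyphenyl)-3,3a-dihydro-1-benzofuran-6(2H)-one | C=CC[C@]12C=C(OC)C(=O)C=C1O[C@@H](c1cc(OC)c(OC)c(OC)c1)[C@H]2C | target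

## Step count and least certain steps

Total step count: 11. Longest linear sequence: 9 steps (steps 1–5 and 8–11, from 1); steps 6 and 7 are the two-step branch to 14.

Step 8 (key step). Two processes are most likely to go wrong. The first is slow enamine formation and slow Michael addition at a carbon flanked by the branched C3 substituent, during which 14 can polymerise or alkylate the catalyst nitrogen. The second is poor facial selectivity at C3a if the C3 stereocentre opposes the catalyst. The fallback replaces catalytic control by a stoichiometric chiral imine. It sets out from 11, which is condensed with (S)-1-phenylethylamine (toluene, MgSO4) to the N-(1-phenylethyl)imine F1. The secondary enamine tautomer of F1 adds to 14 (THF, rt to 40 °C) in the known Michael addition of chiral imines to electrophilic alkenes, giving the adduct imine F2. Buffered aqueous acetic acid hydrolyses F2, and the fallback comes back to the route at 15, which is closed to 17 with pyrrolidine and AcOH as in step 8. The amine antipode is chosen in the same way as the catalyst antipode.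

Step 5. The likely failures are a second allylation, loss of the allyl donor by N-allylation of pyrrolidine, and self-aldol condensation of 9 under amine catalysis. The fallback is a Stork metalloenamine alkylation. It sets out from 9, which is condensed with cyclohexylamine to the N-cyclohexylimine F3. Deprotonation with LiN(iPr)2 (THF, −78 °C) and alkylation with allyl bromide give the allylated imine F4. Hydrolysis in a cold aqueous oxalic acid buffer returns to the route at 11.

Step 9. The likely failures are incomplete enolisation of the hindered enone, or a sulfilimine 19 that fragments slowly, so that material is lost on warming when the allyl dienone begins to rearrange. The fallback changes the oxidant class. It sets out from 17, which is converted with LiN(SiMe3)2 and TMSCl (THF, −78 °C) into the trimethylsilyl dienol ether F5. F5 is oxidised with IBX and 4-methoxypyridine N-oxide (DMSO, rt), and the fallback comes back at 20.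

Step 11. The likely failures are opening of ring B during silylation (ionisation of the benzylic C2–O1 bond, or loss of O1 from C7a), and acid-induced migration of the allyl group in the product during oxidation or isolation. The fallback is a selenoxide elimination. It sets out from 22, prepared as its silyl enol ether 23 with LiN(SiMe3)2 and TMSCl at −78 °C. Treatment with PhSeCl (CH2Cl2, −78 °C) gives the 7-phenylselanyl ketone F6, whose C7 epimers can equilibrate. Oxidation with H2O2 and pyridine (CH2Cl2, 0 °C) leads by syn-elimination toward the C7a hydrogen back to the route at 24.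

## Further compounds

F1 | step 8 | (3S,4R)-2-allyl-4-(tert-butyldimethylsilyloxy)-3-methyl-N-[(1S)-1-phenylethyl]-4-(3,4,5-trimethoxyphenyl)butan-1-imine, both C2 epimers | C=CCC(/C=N/[C@@H](C)c1ccccc1)[C@H](C)[C@@H](O[Si](C)(C)C(C)(C)C)c1cc(OC)c(OC)c(OC)c1
F2 | step 8 | (5R)-5-allyl-5-[(1R,2S)-1-(tert-butyldimethylsilyloxy)-1-(3,4,5-trimethoxyphenyl)propan-2-yl]-1-methoxy-6-{[(1S)-1-phenylethyl]imino}hexan-2-one | C=CC[C@](/C=N/[C@@H](C)c1ccccc1)(CCC(=O)COC)[C@H](C)[C@@H](O[Si](C)(C)C(C)(C)C)c1cc(OC)c(OC)c(OC)c1
F3 | step 5 | (3S,4R)-4-(tert-butyldimethylsilyloxy)-N-cyclohexyl-3-methyl-4-(3,4,5-trimethoxyphenyl)butan-1-imine | C1CCCCC1/N=C/C[C@H](C)[C@@H](O[Si](C)(C)C(C)(C)C)c1cc(OC)c(OC)c(OC)c1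
F4 | step 5 | (3S,4R)-2-allyl-4-(tert-butyldimethylsilyloxy)-N-cyclohexyl-3-methyl-4-(3,4,5-trimethoxyphenyl)butan-1-imine, both C2 epimers | C=CCC(/C=N/C1CCCCC1)[C@H](C)[C@@H](O[Si](C)(C)C(C)(C)C)c1cc(OC)c(OC)c(OC)c1
F5 | step 9 | {[(4S)-4-allyl-4-[(1R,2S)-1-(tert-butyldimethylsilyloxy)-1-(3,4,5-trimethoxyphenyl)propan-2-yl]-6-methoxycyclohexa-1,5-dien-1-yl]oxy}trimethylsilane | C=CC[C@@]1(C=C(OC)C(O[Si](C)(C)C)=CC1)[C@H](C)[C@@H](O[Si](C)(C)C(C)(C)C)c1cc(OC)c(OC)c(OC)c1
F6 | step 11 | 7-(phenylselanyl) derivative of 22: 3a-allyl-5-methoxy-3-methyl-7-(phenylselanyl)-2-(3,4,5-trimethoxyphenyl)-3,3a,7,7a-tetrahydro-1-benzofuran-6(2H)-one, C2, C3, C3a and C7a arranged as in 22, both C7 epimers | C=CC[C@]12C=C(OC)C(=O)C([Se]c3ccccc3)[C@H]1O[C@@H](c1cc(OC)c(OC)c(OC)c1)[C@H]2C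
A1 | alternative 1 | methyl (2R,3S)-5-methoxy-6-(triisopropylsilyloxy)-2-(3,4,5-trimethoxyphenyl)-2,3-dihydro-1-benzofuran-3-carboxylate (cis) | COc1cc2c(cc1O[Si](C(C)C)(C(C)C)C(C)C)O[C@@H](c1cc(OC)c(OC)c(OC)c1)[C@H]2C(=O)OC
A2 | alternative 1 | methyl 2-diazo-2-[5-methoxy-4-(triisopropylsilyloxy)-2-(3,4,5-trimethoxybenzyloxy)phenyl]acetate | COC(=O)C(=[N+]=[N-])c1cc(OC)c(O[Si](C(C)C)(C(C)C)C(C)C)cc1OCc1cc(OC)c(OC)c(OC)c1
A3 | alternative 2 | (2R,3S,3aR,7aR)-3a-allyl-3-methyl-2-(3,4,5-trimethoxyphenyl)-3,3a,7,7a-tetrahydro-1-benzofuran-6(2H)-one (cis-fused; C2, C3 and C3a arranged as in 24) | C=CC[C@]12C=CC(=O)C[C@H]1O[C@@H](c1cc(OC)c(OC)c(OC)c1)[C@H]2C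
A4 | alternative 2 | (1R,2S)-2-(1-allyl-4-oxocyclohexa-2,5-dien-1-yl)-1-(3,4,5-trimethoxyphenyl)propyl acetate | C=CCC1(C=CC(=O)C=C1)[C@H](C)[C@@H](OC(C)=O)c1cc(OC)c(OC)c(OC)c1
A5 | alternative 3 | (4S,5R)-4-methyl-5-(3,4,5-trimethoxyphenyl)dihydrofuran-2(3H)-one (cis) | O=C1O[C@@H](c2cc(OC)c(OC)c(OC)c2)[C@H](C1)C
A6 | alternative 3 | (E)-but-2-enal (crotonaldehyde) | C/C=C/C=O
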